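The constants were chosen freely; the flask was simulated.

Four set-ups share one charge.

common to all: second substrate 0.400 mM; third substrate 2.00 mM

|  | starting material | reagent | time | remark |
|---|---|---|---|---|
| zeta | 2.0 mM | 3.00 mM (fed, over 4.00 s) | 4.0 s | all but reagent at the start; reagent goes in evenly over 4.00 s, the run ends at 4.0 s |
| delta | 2.0 mM | 3.00 mM | 4.0 s | a closed flask charged with all of it at once and left for 4.0 s |
| gamma | 2.0 mM | 3.00 mM |  | a single well-mixed tank run continuously and read at steady state, 4.0 s in it on average |
| theta | 2.0 mM (fed, over 4.00 s) | 3.00 mM | 4.0 s | all but starting material at the start; starting material goes in evenly over 4.00 s, the run ends at 4.0 s |

1. the set-up with the highest amount of target at the outlet or at the end, in percent of the starting material put in ("none" if the first two lie within 2 percentage points) (zeta / delta / gamma / theta / none)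
2. amount of target at the outlet or at the end, in percent of the starting material put in, zeta
3. amount of target at the outlet or at the end, in percent of the starting material put in, delta
4. amount of target at the outlet or at the end, in percent of the starting material put in, gamma
5. amount of target at the outlet or at the end, in percent of the starting material put in, theta

- a step written with two of one species runs at k times the square of its concentration and takes two of it each time
- the stated concentrations are those of everything mixed, before any reaction; amounts are the same in each set-up
- the feed brings no volume worth counting
- run time (zeta): 4.0 s

Starting material has a single way out, through reagent, so the part of it left is exp(−N). Here N is the rate constant 127 L mol⁻¹ s⁻¹ times the time integral of the reagent concentration: the contact number, a pseudo-first-order picture in which reagent stands in for time. It is first reckoned with reagent held at its charge for the whole of delta, which gives 1.52, or 78.2 % target.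

In the first instants of delta, second substrate dimerises with a first half-life of 0.295 s, shorter than the 0.87 s it has by reagent. With both losses integrated together and reagent held at its charge, the estimate is that reagent takes about 0.156 mM of it.

In the middle, starting material (half-life 1.8 s) draws reagent 2.6 times as fast at the start as third substrate (half-life 4.8 s). Reagent is the limiting reagent, 3.00 mM against 4.00 mM of these two, so its level falls and the first number is too high.

At the end of delta, the first answer leaves 0.401 mM of reagent. Put back as a mean of start and end, that gives a contact number of 0.864 and 57.8 % target. These rounds swing from high to low here, so the figure is rough.

The other set-ups are compared at the first round. Zeta's ramp divides the number by two, gamma's tank gives N over one plus N, and theta's target is averaged over the arrival of its starting material. The winner is delta.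

The forecast names delta, with 40.5 % for zeta, 59.3 % for delta, 43.9 % for gamma and 36 % for theta. It holds that the “second substrate mostly removes itself”. Its delta figure comes from stepping the run, not from these rounds, and differs slightly.

The simulation gives delta: 40.5 % for zeta, 59.2 % for delta, 43.9 % for gamma and 35.7 % for theta.

    third substrate + reagent → third product (k1 = 48.2 L mol⁻¹ s⁻¹)
    2 second substrate → homo dimer (k2 = 4240 L mol⁻¹ s⁻¹)
    starting material + reagent → target (k3 = 127 L mol⁻¹ s⁻¹)
    second substrate + reagent → second product (k4 = 267 L mol⁻¹ s⁻¹)

Read back from delta, the 41 % of starting material left means a contact number of 0.892. In delta, part of the gap to full conversion lies in third substrate's draw on reagent and part in the reading time: from 59.2 %, target reaches 64.9 % with that step struck out, and 87.1 % at 40.0 s. For the neighbour with 7.5 mM of reagent, the same two rounds run from 3.81 to 2.87, so 94.3 % target, and that flask holds 92.7 %.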